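The route rests on opening the cyclohexanone between its carbonyl carbon and the neighbouring ring carbon that bears the two methyl groups. In the key step an iron hydride delivers a hydrogen atom to an isopropenyl group, which creates the second methyl and a tertiary radical; this closes the six-membered ring on a pendant nitrile, and hydrolysis of the ketimine gives the target itself. The step exploits the C(CH3)2–C(=O) edge of the carbocycle. Its precursor is an open-chain γ-hydroxy nitrile with the isopropenyl group next to the tertiary carbinol, assembled from (R)-linalool, umbelliferone and 4-oxopentanenitrile by a catalyst-controlled anti ketone allylboration that sets both ring stereocentres.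

Key step: step 6

Remark: in step 5 the (R)-antipode of the diol catalyst is assumed to deliver the allyl group to the Re face of the ketone (CH2CH2CN ranked above CH3); if a model ketone showed the opposite sense, the equally available (S)-antipode would take its place in the same step.

**Step 1**
Reactants: 1 (R)-(−)-linalool, (3R)-3,7-dimethylocta-1,6-dien-3-ol
Product: 3 (3R)-3,7-dimethyloct-6-ene-1,3-diol, via alkylborane 2 (not isolated)
Conditions: 9-BBN (2.2 equiv), THF, 0 °C to rt; then NaOH, 30% H2O2, 0 °C to rt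
Reagents that add atoms: hydrogen peroxide, OO (oxygen of the primary hydroxyl); 9-BBN, C1CC2CCCC(C1)B2 (boron and bicycle held only in 2)
Why: Hydroboration–oxidation: 9-BBN adds anti-Markovnikov to the monosubstituted vinyl group far faster than to the trisubstituted alkene, and the carbinol stereocentre from the chiral pool is not touched.

**Step 2**
Reactants: 3 (3R)-3,7-dimethyloct-6-ene-1,3-diol; 4 umbelliferone (7-hydroxy-2H-chromen-2-one)
Product: 5 7-{[(3R)-3-hydroxy-3,7-dimethyloct-6-en-1-yl]oxy}-2H-chromen-2-one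
Conditions: PPh3, DIAD, THF, 0 °C to rt
Reagents that add atoms: none
Why: Mitsunobu etherification activates only the primary hydroxyl toward the acidic phenol, the tertiary alcohol being inert, and the aryl ether then serves as the protecting group of this oxygen for the rest of the route.

**Step 3**
Reactants: 5 7-{[(3R)-3-hydroxy-3,7-dimethyloct-6-en-1-yl]oxy}-2H-chromen-2-one
Product: 6 7-{[(3R,6E)-3,8-dihydroxy-3,7-dimethyloct-6-en-1-yl]oxy}-2H-chromen-2-one
Conditions: SeO2 (0.3 equiv), t-BuOOH (70% aq., 3 equiv), salicylic acid (cat.), CH2Cl2, rt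
Reagents that add atoms: selenium dioxide, O=[Se]=O (oxygen carrier); tert-butyl hydroperoxide, CC(C)(C)OO (terminal oxidant)
Why: Riley-type allylic oxidation (ene reaction, then 2,3-sigmatropic shift) should hydroxylate the (E)-methyl group of the trisubstituted alkene selectively and leave the alkene E-configured.

**Step 4**
Reactants: 6 7-{[(3R,6E)-3,8-dihydroxy-3,7-dimethyloct-6-en-1-yl]oxy}-2H-chromen-2-one
Product: 7 [(2E,6R)-6-hydroxy-2,6-dimethyl-8-[(2-oxo-2H-chromen-7-yl)oxy]oct-2-en-1-yl]boronic acid
Conditions: B2(OH)4 (1.2 equiv), Pd(MeCN)4(BF4)2 (2 mol%), MeOH, rt, Ar; extraction into degassed PhMe under Ar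
Reagents that add atoms: tetrahydroxydiboron, OB(O)B(O)O
Why: Palladium-catalysed borylation of an allylic alcohol through an η3-allylpalladium intermediate should place boron on the unsubstituted terminus and keep the E geometry, the saturated tertiary alcohol not being ionised.

**Step 5**
Reactants: 7 [(2E,6R)-6-hydroxy-2,6-dimethyl-8-[(2-oxo-2H-chromen-7-yl)oxy]oct-2-en-1-yl]boronic acid; 8 4-oxopentanenitrile (2 equiv)
Product: 10 (4S,5R,8R)-4,8-dihydroxy-4,8-dimethyl-10-[(2-oxo-2H-chromen-7-yl)oxy]-5-(prop-1-en-2-yl)decanenitrile, via borate ester 9 (not isolated)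
Conditions: (R)-3,3'-Br2-BINOL (15 mol%), t-BuOH (2 equiv), 3 Å MS, PhMe, 0 °C to rt; then aq. NaHCO3
Reagents that add atoms: none
Why: Chiral-diol-catalysed allylboration of a ketone runs through a closed Zimmerman–Traxler chair with the (E)-γ-alkyl substituent and the 2-cyanoethyl arm equatorial and the ketone methyl axial, so that bond formation at the γ-carbon (allyl transposition to the isopropenyl group) should give the anti arrangement of tertiary hydroxyl and alkyl chain, while the boron-bound BINOL fixes the absolute sense (4S,5R) independently of the remote carbinol.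

**Step 6**
Reactants: 10 (4S,5R,8R)-4,8-dihydroxy-4,8-dimethyl-10-[(2-oxo-2H-chromen-7-yl)oxy]-5-(prop-1-en-2-yl)decanenitrile
Product: 12 7-{[(3R)-3-hydroxy-5-[(1R,6S)-6-hydroxy-2,2,6-trimethyl-3-oxocyclohexyl]-3-methylpentyl]oxy}-2H-chromen-2-one, via ketimine 11 (not isolated)
Conditions: Fe(acac)3 (30 mol%), PhSiH3 (3 equiv), EtOH, 60 °C, 0.01 M; then 1 M aq. HCl, THF, 0 °C to rt
Reagents that add atoms: water, O (oxygen of the ketone)
Why: Fe(acac)3 and PhSiH3 in EtOH generate an iron hydride that transfers a hydrogen atom to the terminal CH2 of the isopropenyl group (Markovnikov-selective MHAT), which turns it into the second geminal methyl and leaves a tertiary radical on the future quaternary ring carbon; this radical adds to the nitrile carbon, the iminyl radical is reduced and protonated to the N–H ketimine 11, and aqueous acid hydrolyses it to the ketone. The closest known reaction type is the iron-hydride HAT-initiated radical cyclisation of alkenyl nitriles to α-quaternary cycloalkanones. The six-membered carbocycle closes in a 6-exo-dig mode. No stereocentre is created (the new quaternary carbon bears two methyls), and the carbinol and methine centres set in step 5 are not at the radical site, so they should be carried through unchanged. The step needs hydrogen-atom transfer to the electron-rich 1,1-disubstituted alkene in preference to the electron-poor coumarin C3=C4 bond, and ring closure faster than reduction of the radical; the alkene polarity, high dilution and the fully substituted carbinol carbon in the tether (Thorpe–Ingold effect) should secure this.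

**Compound list**
1 | (R)-(−)-linalool, (3R)-3,7-dimethylocta-1,6-dien-3-ol | CC(C)=CCC[C@@](C)(O)C=C | starting material
2 | 9-[(3S)-3-hydroxy-3,7-dimethyloct-6-en-1-yl]-9-borabicyclo[3.3.1]nonane (same spatial arrangement as 1; descriptor changes by priority only) | CC(C)=CCC[C@@](C)(O)CCB1C2CCCC1CCC2 | intermediate
3 | (3R)-3,7-dimethyloct-6-ene-1,3-diol | CC(C)=CCC[C@@](C)(O)CCO | intermediate
4 | umbelliferone, 7-hydroxy-2H-chromen-2-one | Oc1ccc2ccc(=O)oc2c1 | starting material
5 | 7-{[(3R)-3-hydroxy-3,7-dimethyloct-6-en-1-yl]oxy}-2H-chromen-2-one | CC(C)=CCC[C@@](C)(O)CCOc1ccc2ccc(=O)oc2c1 | intermediate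
6 | 7-{[(3R,6E)-3,8-dihydroxy-3,7-dimethyloct-6-en-1-yl]oxy}-2H-chromen-2-one | OC/C(C)=C/CC[C@@](C)(O)CCOc1ccc2ccc(=O)oc2c1 | intermediate
7 | [(2E,6R)-6-hydroxy-2,6-dimethyl-8-[(2-oxo-2H-chromen-7-yl)oxy]oct-2-en-1-yl]boronic acid | OB(O)C/C(C)=C/CC[C@@](C)(O)CCOc1ccc2ccc(=O)oc2c1 | intermediate
8 | 4-oxopentanenitrile | CC(=O)CCC#N | starting material
9 | (3S,4R,7R)-1-cyano-7-hydroxy-3,7-dimethyl-9-[(2-oxo-2H-chromen-7-yl)oxy]-4-(prop-1-en-2-yl)nonan-3-yl dihydrogen borate | N#CCC[C@](C)(OB(O)O)[C@@H](C(C)=C)CC[C@@](C)(O)CCOc1ccc2ccc(=O)oc2c1 | intermediate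
10 | (4S,5R,8R)-4,8-dihydroxy-4,8-dimethyl-10-[(2-oxo-2H-chromen-7-yl)oxy]-5-(prop-1-en-2-yl)decanenitrile | N#CCC[C@](C)(O)[C@@H](C(C)=C)CC[C@@](C)(O)CCOc1ccc2ccc(=O)oc2c1 | intermediate
11 | 7-{[(3R)-3-hydroxy-5-[(1R,6S)-6-hydroxy-3-imino-2,2,6-trimethylcyclohexyl]-3-methylpentyl]oxy}-2H-chromen-2-one | CC1(C)C(=N)CC[C@](C)(O)[C@@H]1CC[C@@](C)(O)CCOc1ccc2ccc(=O)oc2c1 | intermediate
12 | 7-{[(3R)-3-hydroxy-5-[(1R,6S)-6-hydroxy-2,2,6-trimethyl-3-oxocyclohexyl]-3-methylpentyl]oxy}-2H-chromen-2-one (ring hydroxyl cis to the side chain) | CC1(C)C(=O)CC[C@](C)(O)[C@@H]1CC[C@@](C)(O)CCOc1ccc2ccc(=O)oc2c1 | target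

Total step count: 6. Longest linear sequence: 6 steps (1 to 12).

**Steps most likely to fail**

Step 6. After hydrogen-atom transfer the tertiary radical may be reduced to an isopropyl group, or add to the coumarin C3=C4 bond of a second molecule, before it reaches the nitrile; the iron hydride may also reduce the coumarin double bond. The fallback keeps the coumarin out of the radical step; it sets out from 3 and comes back at 12. The primary hydroxyl of 3 is silylated (TBSCl, imidazole, DMF, 0 °C) to the silyl ether F1. Oxidation as in step 3 should give the (E)-allylic alcohol F2, and borylation as in step 4 the allylboronic acid F3. Allylboration of 8 as in step 5 should give, through the borate ester F4, the hydroxy nitrile F5. The iron-hydride cyclisation, now on a molecule without any Michael acceptor, should give through the ketimine F6 the silylated ketone F7. TBAF in THF frees the keto triol F8, whose primary hydroxyl alone enters the Mitsunobu etherification with 4 (PPh3, DIAD, THF) to give 12.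

Step 5. The chair transition state may discriminate too weakly between the methyl and the 2-cyanoethyl arm of ketone 8, which would erode both the anti selectivity and the enantiofacial control that the remote carbinol cannot supply. The fallback moves the tertiary carbinol to a ring-controlled addition; it sets out from 7 and comes back at 12. Boronic acid 7 is esterified with pinacol (MgSO4, Et2O) to the pinacol boronate F9. This adds to 4-oxobutanenitrile (O=CCCC#N, released from its commercial dimethyl acetal) under chiral phosphoric acid catalysis ((R)-TRIP, PhMe, −30 °C, the antipode that directs the allyl group to the Re face of the aldehyde); the aldehyde hydrogen takes the axial place of the methyl, a far better differentiated case, and the reaction should give through the boronate ester F10 the anti secondary alcohol F11. Cyclisation as in step 6 leads through the ketimine F12 to the hydroxy ketone F13, and Dess–Martin periodinane oxidises its secondary alcohol to the 1,4-dione F14. MeTi(OiPr)3 (THF, −20 °C to rt) spares the lactone and the neopentyl-type carbonyl next to the gem-dimethyl carbon; it should add to the other carbonyl from the ring face opposite the neighbouring side chain to give 12.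

Step 4. The allylpalladium intermediate may be captured by the tertiary hydroxyl (tetrahydrofuran formation) or lose its E geometry by syn–anti isomerisation, and the free boronic acid may protodeboronate or oxidise during work-up. The fallback uses a neutral electrophile and a chromatographically stable boron ester; it sets out from 6 and comes back at 12. The allylic hydroxyl of 6 is exchanged for chloride (MsCl, LiCl, 2,4,6-collidine, DMF, 0 °C) to give the allylic chloride F15. Base-free borylation under zerovalent palladium catalysis (Pd2(dba)3, B2pin2, DMSO, 50 °C) should give the pinacol boronate F9, and from F9 the aldehyde sequence described for step 5 leads to 12.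

**Further compounds**
F1 | step 6 | (3R)-1-{[tert-butyl(dimethyl)silyl]oxy}-3,7-dimethyloct-6-en-3-ol | CC(C)=CCC[C@@](C)(O)CCO[Si](C)(C)C(C)(C)C
F2 | step 6 | (2E,6R)-8-{[tert-butyl(dimethyl)silyl]oxy}-2,6-dimethyloct-2-ene-1,6-diol | OC/C(C)=C/CC[C@@](C)(O)CCO[Si](C)(C)C(C)(C)C
F3 | step 6 | [(2E,6R)-8-{[tert-butyl(dimethyl)silyl]oxy}-6-hydroxy-2,6-dimethyloct-2-en-1-yl]boronic acid | OB(O)C/C(C)=C/CC[C@@](C)(O)CCO[Si](C)(C)C(C)(C)C
F4 | step 6 | (3S,4R,7R)-9-{[tert-butyl(dimethyl)silyl]oxy}-1-cyano-7-hydroxy-3,7-dimethyl-4-(prop-1-en-2-yl)nonan-3-yl dihydrogen borate | N#CCC[C@](C)(OB(O)O)[C@@H](C(C)=C)CC[C@@](C)(O)CCO[Si](C)(C)C(C)(C)C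
F5 | step 6 | (4S,5R,8R)-10-{[tert-butyl(dimethyl)silyl]oxy}-4,8-dihydroxy-4,8-dimethyl-5-(prop-1-en-2-yl)decanenitrile | N#CCC[C@](C)(O)[C@@H](C(C)=C)CC[C@@](C)(O)CCO[Si](C)(C)C(C)(C)C
F6 | step 6 | (3R)-1-{[tert-butyl(dimethyl)silyl]oxy}-5-[(1R,6S)-6-hydroxy-3-imino-2,2,6-trimethylcyclohexyl]-3-methylpentan-3-ol | CC1(C)C(=N)CC[C@](C)(O)[C@@H]1CC[C@@](C)(O)CCO[Si](C)(C)C(C)(C)C
F7 | step 6 | (3R,4S)-3-[(3R)-5-{[tert-butyl(dimethyl)silyl]oxy}-3-hydroxy-3-methylpentyl]-4-hydroxy-2,2,4-trimethylcyclohexan-1-one | CC1(C)C(=O)CC[C@](C)(O)[C@@H]1CC[C@@](C)(O)CCO[Si](C)(C)C(C)(C)C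
F8 | step 6 | (3R,4S)-3-[(3R)-3,5-dihydroxy-3-methylpentyl]-4-hydroxy-2,2,4-trimethylcyclohexan-1-one | CC1(C)C(=O)CC[C@](C)(O)[C@@H]1CC[C@@](C)(O)CCO
F9 | step 5 | 7-{[(3R,6E)-3-hydroxy-3,7-dimethyl-8-(4,4,5,5-tetramethyl-1,3,2-dioxaborolan-2-yl)oct-6-en-1-yl]oxy}-2H-chromen-2-one | CC1(C)OB(C/C(C)=C/CC[C@@](C)(O)CCOc2ccc3ccc(=O)oc3c2)OC1(C)C
F10 | step 5 | (4S,5R,8R)-8-hydroxy-8-methyl-10-[(2-oxo-2H-chromen-7-yl)oxy]-5-(prop-1-en-2-yl)-4-[(4,4,5,5-tetramethyl-1,3,2-dioxaborolan-2-yl)oxy]decanenitrile | N#CCC[C@H](OB1OC(C)(C)C(C)(C)O1)[C@@H](C(C)=C)CC[C@@](C)(O)CCOc1ccc2ccc(=O)oc2c1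
F11 | step 5 | (4S,5R,8R)-4,8-dihydroxy-8-methyl-10-[(2-oxo-2H-chromen-7-yl)oxy]-5-(prop-1-en-2-yl)decanenitrile | N#CCC[C@H](O)[C@@H](C(C)=C)CC[C@@](C)(O)CCOc1ccc2ccc(=O)oc2c1
F12 | step 5 | 7-{[(3R)-3-hydroxy-5-[(1R,6S)-6-hydroxy-3-imino-2,2-dimethylcyclohexyl]-3-methylpentyl]oxy}-2H-chromen-2-one | CC1(C)C(=N)CC[C@H](O)[C@@H]1CC[C@@](C)(O)CCOc1ccc2ccc(=O)oc2c1
F13 | step 5 | 7-{[(3R)-3-hydroxy-5-[(1R,6S)-6-hydroxy-2,2-dimethyl-3-oxocyclohexyl]-3-methylpentyl]oxy}-2H-chromen-2-one | CC1(C)C(=O)CC[C@H](O)[C@@H]1CC[C@@](C)(O)CCOc1ccc2ccc(=O)oc2c1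
F14 | step 5 | (3R)-3-{(3R)-3-hydroxy-3-methyl-5-[(2-oxo-2H-chromen-7-yl)oxy]pentyl}-2,2-dimethylcyclohexane-1,4-dione | CC1(C)C(=O)CCC(=O)[C@@H]1CC[C@@](C)(O)CCOc1ccc2ccc(=O)oc2c1
F15 | step 4 | 7-{[(3R,6E)-8-chloro-3-hydroxy-3,7-dimethyloct-6-en-1-yl]oxy}-2H-chromen-2-one | ClC/C(C)=C/CC[C@@](C)(O)CCOc1ccc2ccc(=O)oc2c1
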